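**Plan**
- The retrosynthesis first cuts the four C–CH3 bonds at the two quaternary C(CH3)2 carbons (one in ring A, one in ring C). It then cuts the two ring–CH2–ring bridge bonds and finally the three ring–acyl bonds, arriving at phloroglucinol.
- Enabling feature: in ring A and in ring C the C(CH3)2 carbon, flanked by two oxygen-bearing ring carbons, is the only ring carbon that would be an unsubstituted C–H in the corresponding aromatic acylphloroglucinol ring. Aromatic ring B has no C–H at all.
- Forward: phloroglucinol is acylated to the butyryl and the propionyl ketone. Two butyryl ketones are joined by formaldehyde to a symmetric dimer, and the propionyl ring is then attached through its Mannich base. Because the dimer is symmetric, either of its rings may accept the third ring, and a butyryl ring becomes central ring B.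
- The last operation methylates each outer ring twice at its single free carbon and dearomatises rings A and C. No ring is closed anywhere; all three carbocycles come from phloroglucinol.
- The target has no stereocentre, so no stereochemistry has to be set.

Key step: step 6

Remark: the outer rings of the target are written as one enol tautomer of a freely equilibrating cyclic β-triketone; all tautomers are the same compound.

**Step 1**
Reactants: 1 phloroglucinol (anhydrous); 2 butyryl chloride
Product: 3 1-(2,4,6-trihydroxyphenyl)butan-1-one
Conditions: AlCl3 (4 equiv), PhNO2/CH2Cl2, 0 °C → 40 °C; then ice, 2 M HCl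
Reagents that add atoms: butyryl chloride, CCCC(=O)Cl
Why: Friedel–Crafts acylation of one of the three equivalent ring carbons of phloroglucinol, after which the aluminium-chelated ortho-hydroxy ketone is deactivated toward a second acylation, so the mono-ketone should dominate.

**Step 2**
Reactants: 1 phloroglucinol (anhydrous); 4 propionyl chloride
Product: 5 1-(2,4,6-trihydroxyphenyl)propan-1-one
Conditions: AlCl3 (4 equiv), PhNO2/CH2Cl2, 0 °C → 40 °C; then ice, 2 M HCl
Reagents that add atoms: propionyl chloride, CCC(=O)Cl
Why: the same Friedel–Crafts acylation as in step 1, with the same self-limiting deactivation after the first acyl group has entered.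

**Step 3**
Reactants: 3 1-(2,4,6-trihydroxyphenyl)butan-1-one (4 equiv per formaldehyde); 6 formaldehyde
Product: 8 bis(3-butanoyl-2,4,6-trihydroxyphenyl)methane, via hydroxymethyl ketone 7 (not isolated)
Conditions: 37% aq. CH2O, 1% aq. KOH (1.1 equiv per 3), 0 °C, 10 min, Ar; then 2 M HCl; unreacted 3 recovered
Reagents that add atoms: formaldehyde, C=O
Why: alkaline phenol–formaldehyde condensation (Lederer–Manasse hydroxymethylation to 7, then displacement of the benzylic hydroxyl by a second phenoxide) in which limiting formaldehyde should hold chain growth largely at the dimer, whose two identical rings make its two remaining ring C–H positions equivalent.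

**Step 4**
Reactants: 5 1-(2,4,6-trihydroxyphenyl)propan-1-one (3 equiv); 6 formaldehyde; 9 dimethylamine
Product: 10 1-[3-[(dimethylamino)methyl]-2,4,6-trihydroxyphenyl]propan-1-one
Conditions: 40% aq. Me2NH (1 equiv), 37% aq. CH2O (1 equiv), EtOH, 0 °C → rt; zwitterionic solid filtered off, excess 5 recovered
Reagents that add atoms: formaldehyde, C=O; dimethylamine, CNC
Why: phenolic Mannich reaction in which the iminium ion from formaldehyde and dimethylamine attacks a free ring carbon, while the excess of 5 and precipitation of the zwitterionic mono-adduct should prevent a second aminomethylation.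

**Step 5**
Reactants: 10 1-[3-[(dimethylamino)methyl]-2,4,6-trihydroxyphenyl]propan-1-one; 8 bis(3-butanoyl-2,4,6-trihydroxyphenyl)methane (3 equiv)
Product: 12 all-aromatic trimer 1-[3-[(3-butanoyl-2,4,6-trihydroxyphenyl)methyl]-5-[(2,4,6-trihydroxy-3-propanoylphenyl)methyl]-2,4,6-trihydroxyphenyl]butan-1-one, via ortho-quinone methide 11 (not isolated)
Conditions: 1,4-dioxane, 95 °C, 10 added in portions to 8, Ar stream to sweep out Me2NH; excess 8 recovered
Reagents that add atoms: none
Why: thermal loss of dimethylamine from the Mannich base gives ortho-quinone methide 11, which a free ring carbon of 8 captures in a Friedel–Crafts-type conjugate addition; since 8 is symmetric either of its free positions gives the same trimer with a butyryl ring in the centre, and the excess of 8 with portionwise addition of 10 should hold back self-condensation and a second alkylation.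

**Step 6**
Reactants: 12 all-aromatic trimer; 13 iodomethane (4.2 equiv)
Product: 15 target (filixic acid PBB), via bis(C-methyl) trimer 14 (not isolated)
Conditions: NaOMe (10 equiv), MeI added in portions, MeOH, 0 °C → rt, Ar, dark; then cold 1 M HCl; crystallisation from acetone/EtOAc
Reagents that add atoms: iodomethane, CI
Why: NaOMe turns each outer ring into its phenoxide, which attacks iodomethane in an SN2 reaction through its only unsubstituted ring carbon to give the C-methyl phenol 14; renewed deprotonation and a second SN2 attack from the same carbon create the C(CH3)2 centre and leave the ring as the enolised, cross-conjugated cyclohexadienone trione. The closest known reaction type is the base-mediated C-methylation of acylphloroglucinols to acylfilicinic acids and of C-alkylated acylphloroglucinols to gem-dialkyl dienones. No ring is closed and no stereocentre is created, since each new quaternary carbon carries two identical methyl groups. Site selectivity for the first methylation should come from the substrate: each outer ring offers exactly one C–H carbon, the least hindered and most electron-rich position, while ring B has none and its substituted carbons are shielded by the bridges and the acyl group. The second methyl group should prefer the methyl-bearing carbon over the bulkier bridge-bearing one, and C- over O-methylation should be favoured by the hydrogen-bonding solvent methanol and the soft electrophile. Further methylation should be limited by the four equivalents of iodomethane and by the low nucleophilicity of the delocalised triketone anion, and the low temperature and short contact time should hold back base-induced exchange of the methylene bridges.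

**Compound list**
1 | phloroglucinol (benzene-1,3,5-triol) | Oc1cc(O)cc(O)c1 | starting material
2 | butyryl chloride | CCCC(=O)Cl | starting material
3 | 1-(2,4,6-trihydroxyphenyl)butan-1-one (phlorbutyrophenone) | CCCC(=O)c1c(O)cc(O)cc1O | intermediate
4 | propionyl chloride | CCC(=O)Cl | starting material
5 | 1-(2,4,6-trihydroxyphenyl)propan-1-one (phlorpropiophenone) | CCC(=O)c1c(O)cc(O)cc1O | intermediate
6 | formaldehyde (37% aqueous solution) | C=O | starting material
7 | 1-[3-(hydroxymethyl)-2,4,6-trihydroxyphenyl]butan-1-one (formed in the flask, not isolated) | CCCC(=O)c1c(O)cc(O)c(CO)c1O | intermediate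
8 | bis(3-butanoyl-2,4,6-trihydroxyphenyl)methane, symmetric dimer | CCCC(=O)c1c(O)cc(O)c(Cc2c(O)cc(O)c(C(=O)CCC)c2O)c1O | intermediate
9 | dimethylamine (40% aqueous solution) | CNC | starting material
10 | 1-[3-[(dimethylamino)methyl]-2,4,6-trihydroxyphenyl]propan-1-one, Mannich base | CCC(=O)c1c(O)cc(O)c(CN(C)C)c1O | intermediate
11 | 3,5-dihydroxy-6-methylidene-4-propanoylcyclohexa-2,4-dien-1-one, ortho-quinone methide (formed in the flask, not isolated) | CCC(=O)C1=C(O)C(=C)C(=O)C=C1O | intermediate
12 | 1-[3-[(3-butanoyl-2,4,6-trihydroxyphenyl)methyl]-5-[(2,4,6-trihydroxy-3-propanoylphenyl)methyl]-2,4,6-trihydroxyphenyl]butan-1-one, all-aromatic trimer | CCCC(=O)c1c(O)cc(O)c(Cc2c(O)c(Cc3c(O)cc(O)c(C(=O)CC)c3O)c(O)c(C(=O)CCC)c2O)c1O | intermediate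
13 | iodomethane | CI | starting material
14 | 1-[3-[(3-butanoyl-2,4,6-trihydroxy-5-methylphenyl)methyl]-5-[(2,4,6-trihydroxy-3-methyl-5-propanoylphenyl)methyl]-2,4,6-trihydroxyphenyl]butan-1-one, one C-methyl group on each outer ring (formed in the flask, not isolated) | CCCC(=O)c1c(O)c(C)c(O)c(Cc2c(O)c(Cc3c(O)c(C)c(O)c(C(=O)CC)c3O)c(O)c(C(=O)CCC)c2O)c1O | intermediate
15 | filixic acid PBB: central 1-(2,4,6-trihydroxyphenyl)butan-1-one ring B bearing at C3 a CH2 link to C6 of 2-butanoyl-3,5-dihydroxy-4,4-dimethylcyclohexa-2,5-dien-1-one (ring A) and at C5 a CH2 link to C6 of 3,5-dihydroxy-4,4-dimethyl-2-propanoylcyclohexa-2,5-dien-1-one (ring C); no stereocentre | CCCC(=O)C1=C(O)C(C)(C)C(O)=C(Cc2c(O)c(CC3=C(O)C(C)(C)C(O)=C(C(=O)CC)C3=O)c(O)c(C(=O)CCC)c2O)C1=O | target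

**Step count and risks**
Total step count: 6. Longest linear sequence: 4 steps (steps 1, 3, 5, 6 or steps 2, 4, 5, 6).

Steps most likely to fail:

Step 6. The methylation may spill over to oxygen, to the bridge-bearing carbons of the outer rings or to the substituted carbons of ring B. It may also stop before both methyl groups are in place. The methoxide may in addition cleave and re-form the methylene bridges, which would scramble the butyryl and propionyl rings. Fallback: the four methyl groups are introduced before the bridges, setting out from 3 and 5. Each ketone is C-methylated with iodomethane and NaOMe in methanol to give 2-butanoyl-3,5-dihydroxy-4,4-dimethylcyclohexa-2,5-dien-1-one (butyrylfilicinic acid) F1 and 3,5-dihydroxy-4,4-dimethyl-2-propanoylcyclohexa-2,5-dien-1-one (propionylfilicinic acid) F2. A Mannich reaction of F1 with formaldehyde and dimethylamine gives 2-butanoyl-6-[(dimethylamino)methyl]-3,5-dihydroxy-4,4-dimethylcyclohexa-2,5-dien-1-one F3, which has no free nucleophilic carbon left. Heating F3 with an excess of 3 gives the two-ring compound 2-butanoyl-6-[(3-butanoyl-2,4,6-trihydroxyphenyl)methyl]-3,5-dihydroxy-4,4-dimethylcyclohexa-2,5-dien-1-one F4, which keeps a single free ring carbon. The Mannich base of F2, 6-[(dimethylamino)methyl]-3,5-dihydroxy-4,4-dimethyl-2-propanoylcyclohexa-2,5-dien-1-one F5, is then heated with F4 and the sequence rejoins the route at 15.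

Step 5. The quinone methide may condense with the free ring position of unreacted Mannich base, the trimer may be alkylated again at its two free positions, and bridges may exchange at the reaction temperature. Fallback: the electrophilic carbon is moved to the large partner, setting out from 8. A Mannich reaction of 8 with a deficit of formaldehyde and dimethylamine gives 1-[3-[(3-butanoyl-2,4,6-trihydroxyphenyl)methyl]-5-[(dimethylamino)methyl]-2,4,6-trihydroxyphenyl]butan-1-one F6. Heating F6 with a large excess of the cheap ketone 5 then rejoins the route at 12, and the small excess partner is easily removed.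

Step 3. Chain growth may run past the dimer, because 3 and 8 both keep free ring positions, and methylene-bridged oligomers may form. Fallback: the bridging carbon is delivered as one preformed electrophile per molecule, setting out from 3. A Mannich reaction of excess 3 with formaldehyde and dimethylamine gives 1-[3-[(dimethylamino)methyl]-2,4,6-trihydroxyphenyl]butan-1-one F7. Heating F7 with an excess of 3 in dioxane rejoins the route at 8.

**Further compounds**
F1 | step 6 | 2-butanoyl-3,5-dihydroxy-4,4-dimethylcyclohexa-2,5-dien-1-one (butyrylfilicinic acid) | CCCC(=O)C1=C(O)C(C)(C)C(O)=CC1=O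
F2 | step 6 | 3,5-dihydroxy-4,4-dimethyl-2-propanoylcyclohexa-2,5-dien-1-one (propionylfilicinic acid) | CCC(=O)C1=C(O)C(C)(C)C(O)=CC1=O
F3 | step 6 | 2-butanoyl-6-[(dimethylamino)methyl]-3,5-dihydroxy-4,4-dimethylcyclohexa-2,5-dien-1-one | CCCC(=O)C1=C(O)C(C)(C)C(O)=C(CN(C)C)C1=O
F4 | step 6 | 2-butanoyl-6-[(3-butanoyl-2,4,6-trihydroxyphenyl)methyl]-3,5-dihydroxy-4,4-dimethylcyclohexa-2,5-dien-1-one | CCCC(=O)C1=C(O)C(C)(C)C(O)=C(Cc2c(O)cc(O)c(C(=O)CCC)c2O)C1=O
F5 | step 6 | 6-[(dimethylamino)methyl]-3,5-dihydroxy-4,4-dimethyl-2-propanoylcyclohexa-2,5-dien-1-one | CCC(=O)C1=C(O)C(C)(C)C(O)=C(CN(C)C)C1=O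
F6 | step 5 | 1-[3-[(3-butanoyl-2,4,6-trihydroxyphenyl)methyl]-5-[(dimethylamino)methyl]-2,4,6-trihydroxyphenyl]butan-1-one | CCCC(=O)c1c(O)c(CN(C)C)c(O)c(Cc2c(O)cc(O)c(C(=O)CCC)c2O)c1O
F7 | step 3 | 1-[3-[(dimethylamino)methyl]-2,4,6-trihydroxyphenyl]butan-1-one | CCCC(=O)c1c(O)cc(O)c(CN(C)C)c1O
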